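## Structural features

The target (17) is a drimane: a trans-fused decalin whose ring A (C1–C5, C10) is saturated and carries the C4 gem-dimethyl group, and whose ring B (C5–C10) holds the C7=C8 alkene. Four stereocentres run in a row along C6–C5–C10–C9: the C6 carbinol carbon with its acyloxy group α (equatorial, trans to the angular methyl), the ring-fusion C5 (H α), the quaternary C10 (methyl β), and the fully substituted C9 (hydroxyl α, carboxyl C11 β). C8 carries the C12 aldehyde, so ring B contains a γ-acyloxy enal next to a tertiary α-hydroxy acid. The fragile parts are the (2E,4E,6E)-trienoate (oxidants, nucleophiles, base), the allylic C6 ester, and the acid/aldehyde pair, which can close to a lactol and would compete in any esterification. The real difficulty is threefold. C9 is a tetrasubstituted carbon beside quaternary C10 whose carbon substituent must sit on the hindered β face. The C6 oxygen must be α, the opposite of what hydride addition to a C6 ketone delivers. C11 and C12 must be oxidised in an order that keeps them distinguishable. The key step exploits ring B: C5–C10 with oxygen at C6 and C9, the C7=C8 bond and methyl groups on C8 and C10 is a reduced 2,6-dimethyl-1,4-benzoquinone, and C1–C4 with the gem-dimethyl group is 4-methylpenta-1,3-diene.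

## Logic of the disconnections

17 ⇒ 16. The last bond cut is the O–CH2 bond of a benzylic ester on the C11 carboxyl. A free acid (or its lactol with C12) would compete as a nucleophile when C6 is esterified, so the acid is masked until the end. The forward cleavage must spare the allylic C6 ester, the triene and the enal.

16 ⇒ 14 + 15. The C6–O bond is cut in the sense of an SN2 displacement by the carboxylate of 15. Hydride can reach a C6 ketone only from the α face, so the accessible alcohol is the 6β epimer; displacement with inversion turns that defect into the esterification itself and makes the route convergent. The forward step must favour substitution over anti-elimination toward C5 at a crowded centre.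

14 ⇒ 13. The O–Si bond at C6 is restored. The silyl ether keeps the secondary allylic alcohol out of three oxidations and one methylenation. Its removal must not touch the benzylic ester or the hydroxy enal.

13 ⇒ 12. The C12 carbonyl is taken back to the C8 methyl group. This is the only C–H oxidation of the route and returns to a carbon that the quinone supplies. The forward allylic oxidation must pick C12 and not C6.

12 ⇒ 11. The ester O–C bond on C11 is cut. Masking before the allylic oxidation prevents the acid and the new aldehyde from closing to a lactol. The esterification must work at a carboxyl attached to a fully substituted carbon, which points to carboxylate alkylation.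

11 ⇒ 9 (through 10). C11 is lowered from the carboxyl to the primary alcohol level. This leads back to a 1,2-diol. The oxidation must take the primary alcohol only and must not cleave the C9–C11 bond.

9 ⇒ 8. The C9–O and C11–O bonds are cut to an exocyclic C9=C11 alkene. Adding both oxygens across this alkene from the open α face puts the hydroxyl α and leaves C11 β, the arrangement a carbon nucleophile adding to a C9 ketone cannot give. The forward step must select the exocyclic alkene over C7=C8.

8 ⇒ 7. The C9=C11 bond is cut to the C9 ketone. C11 is the one skeletal carbon the cycloaddition does not provide. The methylenation must work on a carbonyl wedged between C10 and the C8 methyl without enolising through C6–H.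

7 ⇒ 6. The C2–H and C3–H bonds are removed, restoring the C2=C3 alkene left by the cycloaddition. Saturation is placed after C6 is reduced and silylated, when C7=C8 is a shielded, trisubstituted enone alkene. The hydrogenation must discriminate by substitution pattern.

6 ⇒ 5. The O–Si bond at C6 is cut. This is protecting-group bookkeeping only; the demand is clean silylation of an axial, doubly flanked alcohol.

5 ⇒ 4. The C6–H bond is removed, returning C6 to the ketone. Both ring-B oxygens then come from one enedione. The reduction must choose C6 over C9 and 1,2- over 1,4-addition, and it fixes C5 against later epimerisation.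

4 ⇒ 1 + 2 (through 3). C5 is first epimerised back to the cis adduct, then the C1–C10 and C4–C5 bonds are cut. Fourteen of fifteen carbons, ring A, the C7=C8 bond and both ring-B oxygens fall back to two purchasable compounds. The forward cycloaddition needs control of orientation and of the face at C10; C5 is corrected by equilibration.

## Other disconnections considered

Alternative 1: The cut runs through C5–C10 and C8–C9 and unravels both rings into one acyclic triene, the oxazolidinone imide A2. In the forward sense the (E)-4-oxo-enoyl imide of A2 (dienophile C9=C10) is held in two-point chelation by a bis(oxazoline) complex of divalent copper such as [Cu(t-Bu-box)](SbF6)2. It then adds to its own (E,E)-diene (C5=C6–C7=C8) to give the trans-fused bicyclic imide A1.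
- In its favour: all fifteen carbons arrive in one step, with C11 at the carboxyl level and C12 already oxygenated. Four stereocentres are set by one catalyst. The trans fusion comes directly from the transition-state geometry, with no epimerisation to rely on. In these three respects it is the equal or the better of the chosen plan.
- Against it here: A2 needs its own linear synthesis with three defined alkenes. The cycloaddition must create quaternary C10 from a β,β-disubstituted dienophile while the diene terminus C5 is neopentylic, and the 4-oxo group offers the metal a competing chelation site. A1 has its oxygen in the wrong places: a C1 ketone to delete, no oxygen at C6 or C9, the alkene at C6=C7, and a C8 stereocentre that must be destroyed again.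
- Comparison: on structure the alternative wins on carbon count and on the C11/C12 oxidation level, and the chosen plan wins on oxygen at C6 and C9. On mechanism both are catalytic asymmetric [4+2] reactions; the intramolecular one is entropically favoured but sterically more demanding. On step economy the chosen plan spends nothing before its key step, while the alternative would spend steps both making A2 and re-positioning oxygen, so it is not expected to be shorter.

Alternative 2: The cut is the single ring-B bond C8–C9. It leads back to a monocyclic ring-A compound, the iodo keto ester A4, in which C10 carries the α-keto tert-butyl ester and C5 carries the C6–C7=C8–C12 side chain with iodine on C8. In the forward sense CrCl2 (divalent chromium) with catalytic NiCl2 converts the (Z)-alkenyl iodide into an alkenylchromium species. This adds to the C9 ketone, closing ring B by intramolecular 1,2-addition to give the protected core A3.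
- In its favour: A3 already has every oxygen of the target at the right level (C12 as an acetal, C11 as an ester, the C6 oxygen α). No late C–H oxidation and no inversion at C6 are needed, so the end game from A3 is shorter and safer than that of the chosen plan; in this respect it is clearly better. The organochromium reagent tolerates esters, acetals and silyl ethers.
- Against it here: the step forms one bond and one stereocentre only. A4 must already contain C5, C6 and C10, including a quaternary carbon bearing an α-keto ester next to a side chain with a trisubstituted (Z)-iodoalkene, and each needs its own asymmetric chemistry. Alkenylchromium additions to ketones are much slower than to aldehydes. The C9 configuration would rest on a conformational preference of the tether, not on a strong substrate bias such as the α-face osmylation of the chosen plan.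
- Comparison: on structure the product is closer to the target but far less skeleton is built. On mechanism it is a polar chelation-controlled addition against a pericyclic ring construction. On step economy it is shorter after the key step and much longer before it, so the total is expected to be longer.

Alternative 3: The cut removes C4–C5 and C9–C10 in the sense of a polyene cyclisation and leads to (2E,6E)-farnesol A6. In the forward sense an engineered squalene–hopene cyclase protonates the terminal alkene of A6. The chair–chair folded chain closes ring A and then ring B, and loss of the C7 proton releases (−)-drimenol A5.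
- In its favour: one step from a bulk terpene alcohol gives the complete C15 skeleton, the trans fusion and three stereocentres (C5, C9, C10) under enzyme control. C11 is already oxygenated and no carbon is missing. On skeleton construction and ring-fusion control this is better than the chosen plan.
- Against it here: A5 has no oxygen at C6, C9 or C12. C9 would need hydroxylation, C6 would need allylic oxidation followed by carbonyl reduction (which recreates the same configurational problem at C6), and C12 would need the same allylic oxidation as in the chosen route. The enzyme variant must be expressed and works at low substrate loading.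
- Comparison: on structure it is better for carbons and C5/C10, equal for C12 and for the C6 configuration problem, and worse for the oxidation state at C6 and C9, which the quinone supplies at no cost. On mechanism it is an enzyme-controlled cationic cascade against a Lewis-acid cycloaddition with thermodynamic correction. On step economy the gain at the skeleton is expected to be spent again on separate oxidations, so the totals are judged comparable.

Key step: step 1

Remarks on the chemistry (assumptions):
- Drimane numbering is used throughout. α is the face of H-5 and β is the face of the C10 methyl (C15); "11-nor" marks compounds that still lack C11.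
- The target is drawn as the open C11 acid/C12 aldehyde. Its ring–chain tautomer (the 12-hydroxy-11,12-olide lactol) is the same compound at equilibrium.
- The oxazaborolidinium ion from (R)-α,α-diphenylprolinol is assumed to be the enantiomer that leads to (8aS). The (S)-derived catalyst would be used unchanged otherwise if the sense of induction proved opposite.
- (2E,4E,6E)-Octa-2,4,6-trienoic acid is taken as purchasable.

## Route

Step 1
Reactants: 1 2,6-dimethyl-1,4-benzoquinone; 2 4-methylpenta-1,3-diene
Product: 4 (4aS,8aS)-2,5,5,8a-tetramethyl-4a,5,8,8a-tetrahydronaphthalene-1,4-dione (trans-fused; 11-nordrima-2,7-diene-6,9-dione), via cis-fused adduct 3 (not isolated)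
Conditions: oxazaborolidinium triflimide prepared from (R)-α,α-diphenylprolinol, o-tolylboronic acid and Tf2NH (20 mol %), 2 (4 equiv), CH2Cl2, −78 → −20 °C; then DBU (0.5 equiv), rt
Reagents that add atoms: none
Why: The protonated oxazaborolidine binds the C6 carbonyl of 1, the more basic and less hindered one, and lowers the quinone LUMO, whose largest coefficient then lies on the methyl-bearing β-carbon (future C10). Diene 2 reacts through its s-cis conformer in a concerted, asynchronous [4+2] cycloaddition in which its unsubstituted terminus (C1) bonds to C10 ahead of the CMe2 terminus (C4) bonding to C5; the closest known reaction type is the oxazaborolidinium-catalysed Diels–Alder reaction of methyl-substituted 1,4-benzoquinones. Ring A is closed as a six-membered carbocycle by intermolecular [4+2] annulation, both bonds forming on one face of the quinone, so the primary adduct 3 is cis-fused. C10 is controlled by the catalyst, whose aryl group screens one face of the bound enone. C5 is the only enolisable centre (quaternary C10 blocks aromatisation), and DBU equilibrates 3 through the C5=C6 dienolate, which is reprotonated on the α face away from the C15 and 4β-methyl groups to give trans-fused 4. The two ring alkenes of 1 are homotopic, so only orientation and face must be controlled; orientation is secured because electronics and sterics agree (the reverse mode would join the CMe2 terminus to the methyl-bearing carbon), and the diene creates no endo/exo-dependent stereocentre. The Z-methyl of 2 slows the reaction, so excess diene and low temperature are used to keep acid-induced oligomerisation behind the cycloaddition.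

Step 2
Reactants: 4 (4aS,8aS)-2,5,5,8a-tetramethyl-4a,5,8,8a-tetrahydronaphthalene-1,4-dione
Product: 5 (4R,4aS,8aS)-4-hydroxy-2,5,5,8a-tetramethyl-4a,5,8,8a-tetrahydronaphthalen-1(4H)-one (6β-hydroxy-11-nordrima-2,7-dien-9-one)
Conditions: NaBH4 (1.0 equiv), CeCl3·7H2O, MeOH, −78 → −40 °C
Reagents that add atoms: none
Why: Luche 1,2-reduction takes the C6 carbonyl (neighbours C5–H and C7–H) in preference to the C9 carbonyl wedged between quaternary C10 and the C8 methyl; hydride enters from the α face, opposite the syn-axial C15 and 4β-methyl groups, setting the axial 6β (R) alcohol, and C5 can no longer epimerise once C6 is sp3.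

Step 3
Reactants: 5 6β-hydroxy-11-nordrima-2,7-dien-9-one
Product: 6 6β-(tert-butyldimethylsilyloxy)-11-nordrima-2,7-dien-9-one
Conditions: TBSOTf, 2,6-lutidine, CH2Cl2, 0 °C
Reagents that add atoms: tert-butyldimethylsilyl trifluoromethanesulfonate, CC(C)(C)[Si](C)(C)OS(=O)(=O)C(F)(F)F
Why: Silylation with the silyl triflate is the standard way to protect a hindered axial secondary alcohol; the ether shields C6–OH from the later oxidations and adds bulk on the β face of C7=C8; no stereocentre changes.

Step 4
Reactants: 6 6β-(tert-butyldimethylsilyloxy)-11-nordrima-2,7-dien-9-one
Product: 7 6β-(tert-butyldimethylsilyloxy)-11-nordrim-7-en-9-one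
Conditions: H2 (1 atm), RhCl(PPh3)3 (5 mol %), toluene/EtOH, rt
Reagents that add atoms: none
Why: Homogeneous hydrogenation with RhCl(PPh3)3 discriminates by substitution: the cis-disubstituted C2=C3 is reduced while the trisubstituted, conjugated C7=C8, flanked by the axial silyl ether and the C9 carbonyl, is left, and the allylic C6–O bond is not hydrogenolysed as it might be on a palladium surface; no stereocentre is formed.

Step 5
Reactants: 7 6β-(tert-butyldimethylsilyloxy)-11-nordrim-7-en-9-one
Product: 8 6β-(tert-butyldimethylsilyloxy)drima-7,9(11)-diene
Conditions: Cp2TiMe2 (3 equiv), toluene, 70 °C, dark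
Reagents that add atoms: dimethyltitanocene, C[Ti](C)(C1C=CC=C1)C1C=CC=C1
Why: Carbonyl methylenation by the titanium methylidene Cp2Ti=CH2 (formed thermally from Cp2TiMe2) through an oxatitanacyclobutane; the reagent is non-basic, so C6–H is not removed, and the small carbene tolerates a neopentylic, α-branched enone carbonyl where a phosphorus ylide may stall; this adds C11.

Step 6
Reactants: 8 6β-(tert-butyldimethylsilyloxy)drima-7,9(11)-diene
Product: 9 6β-(tert-butyldimethylsilyloxy)drim-7-ene-9α,11-diol
Conditions: OsO4 (3 mol %), NMO (1.1 equiv), acetone/H2O, 0 °C
Reagents that add atoms: osmium tetroxide, O=[Os](=O)(=O)=O; N-methylmorpholine N-oxide, C[N+]1([O-])CCOCC1; water, O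
Why: Catalytic osmium tetroxide dihydroxylation ([3+2] addition, then hydrolysis): the 1,1-disubstituted C9=C11 with its open CH2 terminus should react before C7=C8, which is trisubstituted, inductively deactivated by the allylic silyloxy group and screened on its β face; osmium approaches C9 from the α face, anti to the axial C15 methyl on the adjacent carbon, so O9 is α and C11 stays β (9R).

Step 7
Reactants: 9 6β-(tert-butyldimethylsilyloxy)drim-7-ene-9α,11-diol
Product: 11 6β-(tert-butyldimethylsilyloxy)-9α-hydroxydrim-7-en-11-oic acid, via hydroxy aldehyde 10 (not isolated)
Conditions: TEMPO (0.1 equiv), NaClO2 (2 equiv), NaOCl (2 mol %), MeCN/phosphate buffer pH 6.7, 35 °C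
Reagents that add atoms: sodium chlorite, [Na+].[O-]Cl=O
Why: Oxoammonium oxidation is selective for the primary C11 alcohol (the C9 alcohol is tertiary, C6 is silylated) and chlorite converts aldehyde 10 to the acid as it forms (Pinnick-type), regenerating hypochlorite; C9 has no α-hydrogen, so its configuration is safe.

Step 8
Reactants: 11 6β-(tert-butyldimethylsilyloxy)-9α-hydroxydrim-7-en-11-oic acid
Product: 12 4-methoxybenzyl 6β-(tert-butyldimethylsilyloxy)-9α-hydroxydrim-7-en-11-oate
Conditions: 4-methoxybenzyl chloride, K2CO3, Bu4NI (cat.), DMF, rt
Reagents that add atoms: 4-methoxybenzyl chloride, COc1ccc(CCl)cc1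
Why: Carboxylate O-alkylation (SN2 at the benzylic chloride) is indifferent to the crowding around C11, unlike acyl-transfer esterification, and carbonate does not alkylate the tertiary alcohol; masking the acid now prevents lactol formation once C12 is an aldehyde.

Step 9
Reactants: 12 4-methoxybenzyl 6β-(tert-butyldimethylsilyloxy)-9α-hydroxydrim-7-en-11-oate
Product: 13 4-methoxybenzyl 6β-(tert-butyldimethylsilyloxy)-9α-hydroxy-12-oxodrim-7-en-11-oate
Conditions: SeO2 (1.5 equiv), 1,4-dioxane, 90 °C
Reagents that add atoms: selenium dioxide, O=[Se]=O
Why: Riley allylic oxidation: ene reaction of SeO2 at C7 with hydrogen transfer from C12, [2,3]-sigmatropic shift to the C12 selenite ester and collapse to the aldehyde; oxidation occurs at the more substituted alkene terminus (C8), whose only hydrogen-bearing allylic carbon is C12, while C6 hangs on the less substituted terminus and is silylated.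

Step 10
Reactants: 13 4-methoxybenzyl 6β-(tert-butyldimethylsilyloxy)-9α-hydroxy-12-oxodrim-7-en-11-oate
Product: 14 4-methoxybenzyl 6β,9α-dihydroxy-12-oxodrim-7-en-11-oate
Conditions: HF·pyridine, pyridine, THF, 0 °C → rt
Reagents that add atoms: none
Why: Fluoride-driven Si–O cleavage; buffered HF·pyridine is mild enough for the benzylic ester and the hydroxy enal, and no stereocentre is touched.

Step 11
Reactants: 14 4-methoxybenzyl 6β,9α-dihydroxy-12-oxodrim-7-en-11-oate; 15 (2E,4E,6E)-octa-2,4,6-trienoic acid
Product: 16 4-methoxybenzyl 9α-hydroxy-6α-[(2E,4E,6E)-octa-2,4,6-trienoyloxy]-12-oxodrim-7-en-11-oate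
Conditions: PPh3, DIAD, 15 (2 equiv), toluene, 0 °C → rt
Reagents that add atoms: none
Why: Mitsunobu esterification: the 6β alcohol is activated as its alkoxyphosphonium ion and displaced by the carboxylate of 15 from the α face (SN2), inverting C6 to the 6α (S) ester; the tertiary C9 alcohol is inert, and the electron-poor C7=C8–CHO disfavours ionisation and attack at the fully substituted C8.

Step 12
Reactants: 16 4-methoxybenzyl 9α-hydroxy-6α-[(2E,4E,6E)-octa-2,4,6-trienoyloxy]-12-oxodrim-7-en-11-oate
Product: 17 9α-hydroxy-6α-[(2E,4E,6E)-octa-2,4,6-trienoyloxy]-12-oxodrim-7-en-11-oic acid (target)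
Conditions: TFA, anisole, CH2Cl2, 0 °C
Reagents that add atoms: none
Why: Acidolysis of the 4-methoxybenzyl ester through the stabilised benzylic cation, which anisole traps; the C6 ester is allylic to an electron-poor alkene and C9 carries a carboxyl, so neither ionises, and the triene ester is not protonated productively in a short exposure.

## Compound list

1 | 2,6-dimethyl-1,4-benzoquinone | CC1=CC(=O)C=C(C)C1=O | starting material
2 | 4-methylpenta-1,3-diene | C=CC=C(C)C | starting material
3 | (4aR,8aS)-2,5,5,8a-tetramethyl-4a,5,8,8a-tetrahydronaphthalene-1,4-dione (cis-fused adduct, H-5 β) | O=C1C=C(C)C(=O)[C@@]2(C)CC=CC(C)(C)[C@@H]12 | intermediate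
4 | (4aS,8aS)-2,5,5,8a-tetramethyl-4a,5,8,8a-tetrahydronaphthalene-1,4-dione (trans-fused; 11-nordrima-2,7-diene-6,9-dione) | O=C1C=C(C)C(=O)[C@@]2(C)CC=CC(C)(C)[C@H]12 | intermediate
5 | (4R,4aS,8aS)-4-hydroxy-2,5,5,8a-tetramethyl-4a,5,8,8a-tetrahydronaphthalen-1(4H)-one (6β-hydroxy-11-nordrima-2,7-dien-9-one) | O[C@@H]1C=C(C)C(=O)[C@@]2(C)CC=CC(C)(C)[C@H]12 | intermediate
6 | 6β-(tert-butyldimethylsilyloxy)-11-nordrima-2,7-dien-9-one | CC(C)(C)[Si](C)(C)O[C@@H]1C=C(C)C(=O)[C@@]2(C)CC=CC(C)(C)[C@H]12 | intermediate
7 | 6β-(tert-butyldimethylsilyloxy)-11-nordrim-7-en-9-one | CC(C)(C)[Si](C)(C)O[C@@H]1C=C(C)C(=O)[C@@]2(C)CCCC(C)(C)[C@H]12 | intermediate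
8 | 6β-(tert-butyldimethylsilyloxy)drima-7,9(11)-diene | CC(C)(C)[Si](C)(C)O[C@@H]1C=C(C)C(=C)[C@@]2(C)CCCC(C)(C)[C@H]12 | intermediate
9 | 6β-(tert-butyldimethylsilyloxy)drim-7-ene-9α,11-diol | CC(C)(C)[Si](C)(C)O[C@@H]1C=C(C)[C@](O)(CO)[C@@]2(C)CCCC(C)(C)[C@H]12 | intermediate
10 | 6β-(tert-butyldimethylsilyloxy)-9α-hydroxydrim-7-en-11-al | CC(C)(C)[Si](C)(C)O[C@@H]1C=C(C)[C@](O)(C=O)[C@@]2(C)CCCC(C)(C)[C@H]12 | intermediate
11 | 6β-(tert-butyldimethylsilyloxy)-9α-hydroxydrim-7-en-11-oic acid | CC(C)(C)[Si](C)(C)O[C@@H]1C=C(C)[C@](O)(C(=O)O)[C@@]2(C)CCCC(C)(C)[C@H]12 | intermediate
12 | 4-methoxybenzyl 6β-(tert-butyldimethylsilyloxy)-9α-hydroxydrim-7-en-11-oate | CC(C)(C)[Si](C)(C)O[C@@H]1C=C(C)[C@](O)(C(=O)OCc3ccc(OC)cc3)[C@@]2(C)CCCC(C)(C)[C@H]12 | intermediate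
13 | 4-methoxybenzyl 6β-(tert-butyldimethylsilyloxy)-9α-hydroxy-12-oxodrim-7-en-11-oate | CC(C)(C)[Si](C)(C)O[C@@H]1C=C(C=O)[C@](O)(C(=O)OCc3ccc(OC)cc3)[C@@]2(C)CCCC(C)(C)[C@H]12 | intermediate
14 | 4-methoxybenzyl 6β,9α-dihydroxy-12-oxodrim-7-en-11-oate | O[C@@H]1C=C(C=O)[C@](O)(C(=O)OCc3ccc(OC)cc3)[C@@]2(C)CCCC(C)(C)[C@H]12 | intermediate
15 | (2E,4E,6E)-octa-2,4,6-trienoic acid | C/C=C/C=C/C=C/C(=O)O | starting material
16 | 4-methoxybenzyl 9α-hydroxy-6α-[(2E,4E,6E)-octa-2,4,6-trienoyloxy]-12-oxodrim-7-en-11-oate | C/C=C/C=C/C=C/C(=O)O[C@H]1C=C(C=O)[C@](O)(C(=O)OCc3ccc(OC)cc3)[C@@]2(C)CCCC(C)(C)[C@H]12 | intermediate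
17 | (1S,4S,4aS,8aS)-2-formyl-1-hydroxy-5,5,8a-trimethyl-4-[(2E,4E,6E)-octa-2,4,6-trienoyloxy]-1,4,4a,5,6,7,8,8a-octahydronaphthalene-1-carboxylic acid (9α-hydroxy-6α-trienoyloxy-12-oxodrim-7-en-11-oic acid) | C/C=C/C=C/C=C/C(=O)O[C@H]1C=C(C=O)[C@](O)(C(=O)O)[C@@]2(C)CCCC(C)(C)[C@H]12 | target

## Step count and least certain steps

Total: 12 steps. Longest linear sequence: 12 steps (from 1 and 2 to 17); 15 is purchased and joined in step 11.

Step 1 (key step). The cycloaddition may be slow because the Z-methyl group of 2 disfavours the s-cis conformer; acid-induced oligomerisation of the diene or an uncatalysed background reaction could then erode conversion and facial discrimination, and the base equilibration at C5 could stop short of completion. Fallback, setting out from 1 and 2: the cycloaddition is run without asymmetric induction under forcing achiral activation (SnCl4 in CH2Cl2 at low temperature, or neat under high pressure). This gives the racemic cis adduct, that is 3 together with its mirror image, (4aS,8aR)-2,5,5,8a-tetramethyl-4a,5,8,8a-tetrahydronaphthalene-1,4-dione F1. DBU converts the pair into the racemic trans enedione, that is 4 together with (4aR,8aR)-2,5,5,8a-tetramethyl-4a,5,8,8a-tetrahydronaphthalene-1,4-dione F2. The racemate is resolved by preparative chromatography on a polysaccharide-based chiral stationary phase, and the route is rejoined at 4.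

Step 5. The carbonyl, wedged between C10 and the C8 methyl group, may fail to engage the titanium methylidene before the reagent decays thermally, leaving unchanged ketone. Fallback, setting out from 7: a Peterson olefination. Me3SiCH2Li with anhydrous CeCl3 (THF, −78 °C) adds a small, weakly basic nucleophile to C9 from the α face to give 6β-(tert-butyldimethylsilyloxy)-9α-(trimethylsilylmethyl)-11-nordrim-7-en-9β-ol F3. KH in THF then triggers syn-elimination of the silanolate, and the route is rejoined at 8.

Step 6. Osmylation of the ring alkene C7=C8 may compete with that of C9=C11, or the diol may be dihydroxylated a second time. Fallback, setting out from 7: Wittig reaction with Ph3P=CHOMe (from (methoxymethyl)triphenylphosphonium chloride and KN(SiMe3)2, THF, heating) gives the enol ether 6β-(tert-butyldimethylsilyloxy)-11-methoxydrima-7,9(11)-diene F4 (either alkene geometry serves). Its electron-rich C9=C11 bond should be far more reactive toward OsO4/NMO than C7=C8. α-Face osmylation and loss of methanol from the hemiacetal give hydroxy aldehyde 10, where the route is rejoined; 10 is then oxidised to 11 with NaClO2/NaH2PO4/2-methylbut-2-ene.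

Step 9. The ene step may stall because C7=C8 is deactivated by the oxygen substituents at C6 and C9 and crowded at C7; prolonged heating with selenous acid could then cleave the silyl ether or leave the oxidation at the alcohol stage. Fallback, setting out from 12: hydroxylation and carbonyl formation are separated. Catalytic SeO2 with t-BuOOH in CH2Cl2 at room temperature is expected to stop at the allylic alcohol 4-methoxybenzyl 6β-(tert-butyldimethylsilyloxy)-9α,12-dihydroxydrim-7-en-11-oate F5. MnO2 (CH2Cl2, rt) then oxidises this primary allylic alcohol selectively, and the route is rejoined at 13.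

Step 11. At the crowded C6, anti-elimination of the activated axial oxygen with H-5, or acylation of the reduced azodicarboxylate, may outrun SN2 displacement by the only moderately acidic trienoic acid. Fallback, setting out from 14: activation and displacement are separated. ClCH2SO2Cl/pyridine gives 4-methoxybenzyl 6β-(chloromethanesulfonyloxy)-9α-hydroxy-12-oxodrim-7-en-11-oate F6. Cesium (2E,4E,6E)-octa-2,4,6-trienoate F7 (from 15 and Cs2CO3), with 18-crown-6 in toluene, displaces the sulfonate with inversion, and the route is rejoined at 16.

## Further compounds

F1 | step 1 | (4aS,8aR)-2,5,5,8a-tetramethyl-4a,5,8,8a-tetrahydronaphthalene-1,4-dione (enantiomer of 3) | O=C1C=C(C)C(=O)[C@]2(C)CC=CC(C)(C)[C@H]12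
F2 | step 1 | (4aR,8aR)-2,5,5,8a-tetramethyl-4a,5,8,8a-tetrahydronaphthalene-1,4-dione (enantiomer of 4) | O=C1C=C(C)C(=O)[C@]2(C)CC=CC(C)(C)[C@@H]12
F3 | step 5 | 6β-(tert-butyldimethylsilyloxy)-9α-(trimethylsilylmethyl)-11-nordrim-7-en-9β-ol | CC(C)(C)[Si](C)(C)O[C@@H]1C=C(C)[C@@](O)(C[Si](C)(C)C)[C@@]2(C)CCCC(C)(C)[C@H]12
F4 | step 6 | 6β-(tert-butyldimethylsilyloxy)-11-methoxydrima-7,9(11)-diene (alkene geometry not defined) | CC(C)(C)[Si](C)(C)O[C@@H]1C=C(C)C(=COC)[C@@]2(C)CCCC(C)(C)[C@H]12
F5 | step 9 | 4-methoxybenzyl 6β-(tert-butyldimethylsilyloxy)-9α,12-dihydroxydrim-7-en-11-oate | CC(C)(C)[Si](C)(C)O[C@@H]1C=C(CO)[C@](O)(C(=O)OCc3ccc(OC)cc3)[C@@]2(C)CCCC(C)(C)[C@H]12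
F6 | step 11 | 4-methoxybenzyl 6β-(chloromethanesulfonyloxy)-9α-hydroxy-12-oxodrim-7-en-11-oate | ClCS(=O)(=O)O[C@@H]1C=C(C=O)[C@](O)(C(=O)OCc3ccc(OC)cc3)[C@@]2(C)CCCC(C)(C)[C@H]12
F7 | step 11 | cesium (2E,4E,6E)-octa-2,4,6-trienoate | C/C=C/C=C/C=C/C(=O)[O-].[Cs+]
A1 | alternative 1 | trans-fused 1-oxodrim-6-ene imide with C12 silyl ether (cycloaddition product) | C1=C[C@H](CO[Si](C)(C)C(C)(C)C)[C@H](C(=O)N3CCOC3=O)[C@@]2(C)C(=O)CCC(C)(C)[C@H]12
A2 | alternative 1 | 3-[(2E,8E,10E)-12-(tert-butyldimethylsilyloxy)-3,7,7-trimethyl-4-oxododeca-2,8,10-trienoyl]oxazolidin-2-one | O=C1OCCN1C(=O)/C=C(\C)C(=O)CCC(C)(C)/C=C/C=C/CO[Si](C)(C)C(C)(C)C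
A3 | alternative 2 | protected target core (C6 triethylsilyl ether, C12 diethyl acetal, C11 tert-butyl ester) | CC[Si](CC)(CC)O[C@H]1C=C(C(OCC)OCC)[C@](O)(C(=O)OC(C)(C)C)[C@@]2(C)CCCC(C)(C)[C@H]12
A4 | alternative 2 | 8,9-seco iodo keto ester: tert-butyl α-keto ester on C10, (Z)-iodoalkene acetal side chain on C5 | CC[Si](CC)(CC)O[C@@H](/C=C(\I)C(OCC)OCC)[C@H]1C(C)(C)CCC[C@]1(C)C(=O)C(=O)OC(C)(C)C
A5 | alternative 3 | (−)-drimenol (drim-7-en-11-ol) | C1C=C(C)[C@H](CO)[C@@]2(C)CCCC(C)(C)[C@H]12
A6 | alternative 3 | (2E,6E)-farnesol | CC(C)=CCC/C(C)=C/CC/C(C)=C/CO
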